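## Retrosynthetic overview

1. The 20-membered macrolactam is opened at the cinnamoyl amide (nitrogen of the aminopropyl end). The (Z)-cinnamic acid is cut at the aryl C8–vinyl bond (Suzuki coupling with (Z)-3-iodoacrylic acid). The (Z)-acrylamide on C9b is cut at its C=C bond (Still–Gennari olefination of a C9b aldehyde that is unmasked from an allyl group).
2. The tricyclic core is traced in one flask to a racemic α-aryl aldehyde and methyl vinyl ketone: enamine Michael addition sets quaternary C9b, an aldol reaction closes the cyclohexanone, and the aldolate oxygen displaces an ortho fluoride to close the dihydrofuran by the O5–C5a bond.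
3. Enabling feature: O5 sits on C4a, which is β to the C3 ketone (O–C4a–C4–C3=O is an aldol pattern) and next to the aryl-bearing quaternary C9b. An aldolate oxygen is therefore born five atoms from aryl carbon C5a, only the cis-fused dihydrofuran can close, and the reversible aldol corrects C4a to the configuration dictated by C9b.
4. Ring order: cyclohexanone, then dihydrofuran (both in the key step), macrolactam last.

Key step: step 3

Assumption: the sense of induction of the proline sulfonamide catalyst in step 3 is assigned on the first run; both antipodes are available and the one that gives the (S)-configured quaternary centre is used.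
Assumption: the di-Boc-spermidine with a free 4-aminobutyl end used in step 8 is taken as a catalogue compound (otherwise three standard steps from N-Boc-1,3-diaminopropane).

## Route

Step 1
Reactants: 1 (5-bromo-2-fluorophenyl)acetonitrile; 2 allyl bromide
Product: 3 rac-2-(5-bromo-2-fluorophenyl)pent-4-enenitrile
Conditions: LiHMDS (1.05 equiv), THF, −78 °C; then 2, −78 → 0 °C
Reagents that add atoms: none
Why: The benzylic nitrile is deprotonated cleanly by LiHMDS and the anion is C-allylated (SN2); the new centre is racemic and is re-made in step 3 through a planar enamine.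

Step 2
Reactants: 3 rac-2-(5-bromo-2-fluorophenyl)pent-4-enenitrile
Product: 4 rac-2-(5-bromo-2-fluorophenyl)pent-4-enal
Conditions: DIBAL-H (1.2 equiv), toluene, −78 °C; aq. Rochelle salt
Reagents that add atoms: water, O
Why: DIBAL-H adds once to the nitrile and the N-aluminio imine is hydrolysed on work-up (nitrile-to-aldehyde reduction), while aryl bromide, aryl fluoride and alkene are inert at −78 °C.

Step 3
Reactants: 4 rac-2-(5-bromo-2-fluorophenyl)pent-4-enal; 5 but-3-en-2-one (methyl vinyl ketone)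
Product: 8 (4aR,9bS)-8-bromo-9b-(prop-2-en-1-yl)-1,2,4a,9b-tetrahydrodibenzo[b,d]furan-3(4H)-one, via keto aldehyde 6 (not isolated), via cis-ketol 7 (not isolated)
Conditions: N-(4-dodecylphenylsulfonyl)prolinamide (20 mol%), 5 (1.5 equiv), DCE, 23 °C; evaporate; KOtBu (1.25 equiv), DMSO–THF, 20 → 45 °C; AcOH
Reagents that add atoms: none
Why: The amine catalyst converts 4 into its enamine, which adds to methyl vinyl ketone on the face left open by the sulfonamide N–H (enamine Michael addition, as in the organocatalytic asymmetric Robinson annulation of α-aryl-α-alkyl aldehydes) and sets the quaternary centre of 6; after removal of excess enone, KOtBu forms the methyl-ketone enolate, which closes the cyclohexanone by aldol addition to the neopentyl aldehyde, and the aldolate oxygen of 7 then displaces the ortho fluoride through a Meisenheimer intermediate (intramolecular SNAr etherification, known for 2-(2-fluoroaryl)alkanols and in tandem aldol–SNAr sequences). The cyclohexanone closes in a 6-(enolexo)-exo-trig aldol and the dihydrofuran in a 5-exo-trig addition–elimination at C5a. C9b is controlled by the catalyst; C4a is controlled by the substrate, because only the ketol with oxygen cis to the aryl group can reach C5a, and the trans ketol returns by retro-aldol to 6, whose quaternary centre carries no second formyl group and so cannot racemise. The step needs O-arylation to win over dehydration of the ketol and over C-arylation by the ketone enolate: fluoride as leaving group with bromine para to it, the five-membered transition state and the higher nucleophilicity of the alkoxide should secure this, and water lost by E1cB can re-add as hydroxide to the enone in DMSO, so the ketol stays accessible. The base is limited to one equivalent beyond the acidic catalyst so that the β-aryloxy ketone product is not re-opened by E1cB elimination.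

Step 4
Reactants: 8 (4aR,9bS)-8-bromo-9b-(prop-2-en-1-yl)-1,2,4a,9b-tetrahydrodibenzo[b,d]furan-3(4H)-one
Product: 9 (4aR,9bS)-8-bromo-9b-[(1E)-prop-1-en-1-yl]-1,2,4a,9b-tetrahydrodibenzo[b,d]furan-3(4H)-one
Conditions: RuHCl(CO)(PPh3)3 (5 mol%), toluene, 80 °C
Reagents that add atoms: none
Why: Ru–H insertion and β-hydride elimination (olefin isomerisation) move the terminal double bond to the internal position next to the quaternary carbon, where it cannot migrate further; no stereocentre is touched and the propenyl geometry is irrelevant.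

Step 5
Reactants: 9 (4aR,9bS)-8-bromo-9b-[(1E)-prop-1-en-1-yl]-1,2,4a,9b-tetrahydrodibenzo[b,d]furan-3(4H)-one
Product: 10 (4aR,9bS)-8-bromo-3-oxo-1,2,3,4,4a,9b-hexahydrodibenzo[b,d]furan-9b-carbaldehyde
Conditions: O3, CH2Cl2–MeOH, −78 °C; Me2S
Reagents that add atoms: ozone, [O-][O+]=O
Why: Ozonolysis with reductive work-up cleaves the only alkene to the C9b aldehyde, while the bromoaryl ether and the ketone are inert at −78 °C when an indicator dye marks the end point.

Step 6
Reactants: 10 (4aR,9bS)-8-bromo-3-oxo-1,2,3,4,4a,9b-hexahydrodibenzo[b,d]furan-9b-carbaldehyde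
Product: 11 methyl (2Z)-3-[(4aR,9bS)-8-bromo-3-oxo-1,2,3,4,4a,9b-hexahydrodibenzo[b,d]furan-9b-yl]prop-2-enoate
Conditions: (CF3CH2O)2P(O)CH2CO2Me, KHMDS, 18-crown-6, THF, −78 °C
Reagents that add atoms: methyl bis(2,2,2-trifluoroethyl)phosphonoacetate, COC(=O)CP(=O)(OCC(F)(F)F)OCC(F)(F)F
Why: In the Still–Gennari variant of the Horner–Wadsworth–Emmons reaction the electron-poor phosphonate eliminates from the kinetic adduct faster than it equilibrates, which gives the Z-enoate, and the aldehyde reacts in preference to the ketone.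

Step 7
Reactants: 11 methyl (2Z)-3-[(4aR,9bS)-8-bromo-3-oxo-1,2,3,4,4a,9b-hexahydrodibenzo[b,d]furan-9b-yl]prop-2-enoate
Product: 12 (2Z)-3-[(4aR,9bS)-8-bromo-3-oxo-1,2,3,4,4a,9b-hexahydrodibenzo[b,d]furan-9b-yl]prop-2-enoic acid
Conditions: Me3SnOH, 1,2-dichloroethane, 70 °C; 1 M HCl wash
Reagents that add atoms: trimethyltin hydroxide, C[Sn](C)(C)O
Why: Trimethyltin hydroxide cleaves the methyl ester under near-neutral conditions, which avoids base-induced opening of the β-aryloxy ketone and Z-to-E isomerisation.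

Step 8
Reactants: 12 (2Z)-3-[(4aR,9bS)-8-bromo-3-oxo-1,2,3,4,4a,9b-hexahydrodibenzo[b,d]furan-9b-yl]prop-2-enoic acid; 13 tert-butyl (4-aminobutyl)[3-((tert-butoxycarbonyl)amino)propyl]carbamate
Product: 14 tert-butyl {4-[(2Z)-3-((4aR,9bS)-8-bromo-3-oxo-1,2,3,4,4a,9b-hexahydrodibenzo[b,d]furan-9b-yl)prop-2-enamido]butyl}[3-((tert-butoxycarbonyl)amino)propyl]carbamate
Conditions: EDC·HCl, HOBt, iPr2NEt, CH2Cl2, 0 → 23 °C
Reagents that add atoms: none
Why: Carbodiimide/HOBt amide coupling acylates the only free amine of 13, so the acrylamide is formed at the aminobutyl end alone.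

Step 9
Reactants: 14 tert-butyl {4-[(2Z)-3-((4aR,9bS)-8-bromo-3-oxo-1,2,3,4,4a,9b-hexahydrodibenzo[b,d]furan-9b-yl)prop-2-enamido]butyl}[3-((tert-butoxycarbonyl)amino)propyl]carbamate
Product: 15 the 8-(4,4,5,5-tetramethyl-1,3,2-dioxaborolan-2-yl) analogue of 14 (same (4aR,9bS) and Z descriptors)
Conditions: B2pin2, Pd(dppf)Cl2 (5 mol%), KOAc, 1,4-dioxane, 80 °C
Reagents that add atoms: bis(pinacolato)diboron, CC1(C)OB(OC1(C)C)B1OC(C)(C)C(C)(C)O1
Why: Miyaura borylation of the aryl bromide with the weak base KOAc tolerates the amide, the carbamates, the ketone and the hindered Z-acrylamide.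

Step 10
Reactants: 15 aryl pinacol boronate; 16 (2Z)-3-iodoprop-2-enoic acid
Product: 17 (2Z)-3-[(4aR,9bS)-9b-{(1Z)-3-[(4-{(tert-butoxycarbonyl)[3-((tert-butoxycarbonyl)amino)propyl]amino}butyl)amino]-3-oxoprop-1-en-1-yl}-3-oxo-1,2,3,4,4a,9b-hexahydrodibenzo[b,d]furan-8-yl]prop-2-enoic acid
Conditions: Pd(PPh3)4 (5 mol%), K3PO4, THF–H2O, 23 → 40 °C; citric acid to pH 4
Reagents that add atoms: none
Why: In the Suzuki–Miyaura coupling, oxidative addition to the (Z)-vinyl iodide and reductive elimination both retain the alkene geometry, so the Z-cinnamic acid should be obtained directly.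

Step 11
Reactants: 17 Z-cinnamic acid
Product: 18 pentafluorophenyl ester of 17
Conditions: C6F5OH, EDC·HCl, CH2Cl2, 0 → 23 °C
Reagents that add atoms: pentafluorophenol, Oc1c(F)c(F)c(F)c(F)c1F
Why: Carbodiimide esterification gives an active ester that survives the acid of the next step, and DMAP is left out so that the Z-alkene is not isomerised by reversible conjugate addition.

Step 12
Reactants: 18 pentafluorophenyl ester
Product: 20 target macrolactam CNP0415009.2 (quaternary carbon S, ether-bearing CH R, both alkenes Z), via diamine bis(trifluoroacetate) 19 (not isolated)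
Conditions: TFA–CH2Cl2 (1:4), 0 °C; evaporate; syringe-pump addition to iPr2NEt, MeCN, 1 mM, 40 °C
Reagents that add atoms: none
Why: Acidolysis removes both Boc groups and the active ester then undergoes macrolactamisation under high dilution, in which the primary amine of the aminopropyl end should be acylated in preference to the more hindered secondary amine.

## Compound list

1 | (5-bromo-2-fluorophenyl)acetonitrile | N#CCc1cc(Br)ccc1F | starting material
2 | allyl bromide (3-bromoprop-1-ene) | C=CCBr | starting material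
3 | rac-2-(5-bromo-2-fluorophenyl)pent-4-enenitrile | C=CCC(C#N)c1cc(Br)ccc1F | intermediate
4 | rac-2-(5-bromo-2-fluorophenyl)pent-4-enal | C=CCC(C=O)c1cc(Br)ccc1F | intermediate
5 | but-3-en-2-one (methyl vinyl ketone) | CC(=O)C=C | starting material
6 | (2S)-2-(5-bromo-2-fluorophenyl)-5-oxo-2-(prop-2-en-1-yl)hexanal | CC(=O)CC[C@](C=O)(CC=C)c1cc(Br)ccc1F | intermediate
7 | (3R,4S)-4-(5-bromo-2-fluorophenyl)-3-hydroxy-4-(prop-2-en-1-yl)cyclohexan-1-one (hydroxyl cis to aryl; potassium alkoxide in the flask) | O=C1CC[C@](CC=C)(c2cc(Br)ccc2F)[C@H](O)C1 | intermediate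
8 | (4aR,9bS)-8-bromo-9b-(prop-2-en-1-yl)-1,2,4a,9b-tetrahydrodibenzo[b,d]furan-3(4H)-one | O=C1CC[C@]2(CC=C)c3cc(Br)ccc3O[C@@H]2C1 | intermediate
9 | (4aR,9bS)-8-bromo-9b-[(1E)-prop-1-en-1-yl]-1,2,4a,9b-tetrahydrodibenzo[b,d]furan-3(4H)-one | O=C1CC[C@]2(/C=C/C)c3cc(Br)ccc3O[C@@H]2C1 | intermediate
10 | (4aR,9bS)-8-bromo-3-oxo-1,2,3,4,4a,9b-hexahydrodibenzo[b,d]furan-9b-carbaldehyde | O=C1CC[C@]2(C=O)c3cc(Br)ccc3O[C@@H]2C1 | intermediate
11 | methyl (2Z)-3-[(4aR,9bS)-8-bromo-3-oxo-1,2,3,4,4a,9b-hexahydrodibenzo[b,d]furan-9b-yl]prop-2-enoate | O=C1CC[C@]2(/C=C\C(=O)OC)c3cc(Br)ccc3O[C@@H]2C1 | intermediate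
12 | (2Z)-3-[(4aR,9bS)-8-bromo-3-oxo-1,2,3,4,4a,9b-hexahydrodibenzo[b,d]furan-9b-yl]prop-2-enoic acid | O=C1CC[C@]2(/C=C\C(=O)O)c3cc(Br)ccc3O[C@@H]2C1 | intermediate
13 | tert-butyl (4-aminobutyl)[3-((tert-butoxycarbonyl)amino)propyl]carbamate | NCCCCN(CCCNC(=O)OC(C)(C)C)C(=O)OC(C)(C)C | starting material
14 | tert-butyl {4-[(2Z)-3-((4aR,9bS)-8-bromo-3-oxo-1,2,3,4,4a,9b-hexahydrodibenzo[b,d]furan-9b-yl)prop-2-enamido]butyl}[3-((tert-butoxycarbonyl)amino)propyl]carbamate | O=C1CC[C@]2(/C=C\C(=O)NCCCCN(CCCNC(=O)OC(C)(C)C)C(=O)OC(C)(C)C)c3cc(Br)ccc3O[C@@H]2C1 | intermediate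
15 | 8-(4,4,5,5-tetramethyl-1,3,2-dioxaborolan-2-yl) analogue of 14, (4aR,9bS), Z | O=C1CC[C@]2(/C=C\C(=O)NCCCCN(CCCNC(=O)OC(C)(C)C)C(=O)OC(C)(C)C)c3cc(B4OC(C)(C)C(C)(C)O4)ccc3O[C@@H]2C1 | intermediate
16 | (2Z)-3-iodoprop-2-enoic acid | OC(=O)/C=C\I | starting material
17 | (2Z)-3-[(4aR,9bS)-9b-{(1Z)-3-[(4-{(tert-butoxycarbonyl)[3-((tert-butoxycarbonyl)amino)propyl]amino}butyl)amino]-3-oxoprop-1-en-1-yl}-3-oxo-1,2,3,4,4a,9b-hexahydrodibenzo[b,d]furan-8-yl]prop-2-enoic acid | O=C1CC[C@]2(/C=C\C(=O)NCCCCN(CCCNC(=O)OC(C)(C)C)C(=O)OC(C)(C)C)c3cc(/C=C\C(=O)O)ccc3O[C@@H]2C1 | intermediate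
18 | pentafluorophenyl ester of 17 | O=C1CC[C@]2(/C=C\C(=O)NCCCCN(CCCNC(=O)OC(C)(C)C)C(=O)OC(C)(C)C)c3cc(/C=C\C(=O)Oc4c(F)c(F)c(F)c(F)c4F)ccc3O[C@@H]2C1 | intermediate
19 | bis(trifluoroacetate) of the Boc-free diamine pentafluorophenyl ester | O=C1CC[C@]2(/C=C\C(=O)NCCCCNCCCN)c3cc(/C=C\C(=O)Oc4c(F)c(F)c(F)c(F)c4F)ccc3O[C@@H]2C1.OC(=O)C(F)(F)F.OC(=O)C(F)(F)F | intermediate
20 | target CNP0415009.2: (Z,Z)-macrolactam, quaternary carbon S, ether-bearing CH R, cis-fused | O=C1CC[C@]23/C=C\C(=O)NCCCCNCCCNC(=O)/C=C\c4ccc(c2c4)O[C@@H]3C1 | target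

## Step count and risks

Total step count: 12. Longest linear sequence: 12 (steps 1 to 12; compounds 2, 5, 13 and 16 are purchased).

Step 3. Loss of water from the ketol or attack of tert-butoxide on the formyl group may drain the aldolate before the weakly activated fluoroarene is substituted. The fallback sets out from 6, which is isolated after the amine-catalysed stage. Catalytic KOtBu in tBuOH–THF at 0 °C closes it to the ketol 7; the trans epimer is resubmitted to the same equilibrating conditions. NaBH4 in MeOH reduces 7 to (3R,4S)-4-(5-bromo-2-fluorophenyl)-4-(prop-2-en-1-yl)cyclohexane-1,3-diol F1 (C1 epimers), which can neither dehydrate to an enone nor undergo retro-aldol cleavage. NaH in DMF at 90 °C then closes the dihydrofuran by intramolecular SNAr to (4aR,9bS)-8-bromo-9b-(prop-2-en-1-yl)-1,2,3,4,4a,9b-hexahydrodibenzo[b,d]furan-3-ol F2. Dess–Martin oxidation returns the route to 8.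

Step 12. Intermolecular acylation (oligomer formation) or acylation at the secondary amine may compete with closure of the 20-membered ring at the cinnamoyl carbonyl. The fallback closes the ring at the other amide and sets out from 11.
- Acid 16 is coupled (EDC, HOBt) with tert-butyl (3-aminopropyl)[4-((tert-butoxycarbonyl)amino)butyl]carbamate (NCCCN(CCCCNC(=O)OC(C)(C)C)C(=O)OC(C)(C)C, the regioisomer of 13) to give tert-butyl [4-((tert-butoxycarbonyl)amino)butyl]{3-[(2Z)-3-iodoprop-2-enamido]propyl}carbamate F5.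
- Miyaura borylation of 11 gives methyl (2Z)-3-[(4aR,9bS)-3-oxo-8-(4,4,5,5-tetramethyl-1,3,2-dioxaborolan-2-yl)-1,2,3,4,4a,9b-hexahydrodibenzo[b,d]furan-9b-yl]prop-2-enoate F6.
- Suzuki coupling of the two gives the Z-cinnamamide methyl ester F7.
- Me3SnOH gives the Z-acrylic acid F8, and C6F5OH/EDC its pentafluorophenyl ester F9.
- TFA gives the diamine bis(trifluoroacetate) F10, which is cyclised under high dilution at the acryloyl carbonyl with the aminobutyl nitrogen to give 20.

Step 6. Slow addition to the neopentyl aldehyde may force a higher temperature, at which the adducts equilibrate and Z-selectivity is lost. The fallback sets out from 10. The Ohira–Bestmann reagent (dimethyl (1-diazo-2-oxopropyl)phosphonate, K2CO3, MeOH) gives (4aR,9bS)-8-bromo-9b-ethynyl-1,2,4a,9b-tetrahydrodibenzo[b,d]furan-3(4H)-one F3. Oxidative methoxycarbonylation (PdCl2, CuCl2, NaOAc, CO, MeOH) gives methyl 3-[(4aR,9bS)-8-bromo-3-oxo-1,2,3,4,4a,9b-hexahydrodibenzo[b,d]furan-9b-yl]prop-2-ynoate F4. Lindlar semi-hydrogenation (H2, Pd/CaCO3/Pb, quinoline) adds hydrogen syn and rejoins the route at 11.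

Further compounds
F1 | step 3 | (3R,4S)-4-(5-bromo-2-fluorophenyl)-4-(prop-2-en-1-yl)cyclohexane-1,3-diol (C1 epimers) | OC1CC[C@](CC=C)(c2cc(Br)ccc2F)[C@H](O)C1
F2 | step 3 | (4aR,9bS)-8-bromo-9b-(prop-2-en-1-yl)-1,2,3,4,4a,9b-hexahydrodibenzo[b,d]furan-3-ol (C3 epimers) | OC1CC[C@]2(CC=C)c3cc(Br)ccc3O[C@@H]2C1
F3 | step 6 | (4aR,9bS)-8-bromo-9b-ethynyl-1,2,4a,9b-tetrahydrodibenzo[b,d]furan-3(4H)-one | O=C1CC[C@]2(C#C)c3cc(Br)ccc3O[C@@H]2C1
F4 | step 6 | methyl 3-[(4aR,9bS)-8-bromo-3-oxo-1,2,3,4,4a,9b-hexahydrodibenzo[b,d]furan-9b-yl]prop-2-ynoate | O=C1CC[C@]2(C#CC(=O)OC)c3cc(Br)ccc3O[C@@H]2C1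
F5 | step 12 | tert-butyl [4-((tert-butoxycarbonyl)amino)butyl]{3-[(2Z)-3-iodoprop-2-enamido]propyl}carbamate | I/C=C\C(=O)NCCCN(CCCCNC(=O)OC(C)(C)C)C(=O)OC(C)(C)C
F6 | step 12 | methyl (2Z)-3-[(4aR,9bS)-3-oxo-8-(4,4,5,5-tetramethyl-1,3,2-dioxaborolan-2-yl)-1,2,3,4,4a,9b-hexahydrodibenzo[b,d]furan-9b-yl]prop-2-enoate | O=C1CC[C@]2(/C=C\C(=O)OC)c3cc(B4OC(C)(C)C(C)(C)O4)ccc3O[C@@H]2C1
F7 | step 12 | methyl (2Z)-3-[(4aR,9bS)-8-{(1Z)-3-[(3-{(tert-butoxycarbonyl)[4-((tert-butoxycarbonyl)amino)butyl]amino}propyl)amino]-3-oxoprop-1-en-1-yl}-3-oxo-1,2,3,4,4a,9b-hexahydrodibenzo[b,d]furan-9b-yl]prop-2-enoate | O=C1CC[C@]2(/C=C\C(=O)OC)c3cc(/C=C\C(=O)NCCCN(CCCCNC(=O)OC(C)(C)C)C(=O)OC(C)(C)C)ccc3O[C@@H]2C1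
F8 | step 12 | carboxylic acid from F7 | O=C1CC[C@]2(/C=C\C(=O)O)c3cc(/C=C\C(=O)NCCCN(CCCCNC(=O)OC(C)(C)C)C(=O)OC(C)(C)C)ccc3O[C@@H]2C1
F9 | step 12 | pentafluorophenyl ester of F8 | O=C1CC[C@]2(/C=C\C(=O)Oc4c(F)c(F)c(F)c(F)c4F)c3cc(/C=C\C(=O)NCCCN(CCCCNC(=O)OC(C)(C)C)C(=O)OC(C)(C)C)ccc3O[C@@H]2C1
F10 | step 12 | bis(trifluoroacetate) of the Boc-free diamine from F9 | O=C1CC[C@]2(/C=C\C(=O)Oc4c(F)c(F)c(F)c(F)c4F)c3cc(/C=C\C(=O)NCCCNCCCCN)ccc3O[C@@H]2C1.OC(=O)C(F)(F)F.OC(=O)C(F)(F)F
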